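The plan hinges on cutting C9–C10, the bond tying spiro carbon C10 of ring A to methine C9 beside quaternary C8. The feature used is the lactone oxygen on C20. Through it, ring A and the future ring C are first united by an ordinary ester coupling, so the congested bond is made intramolecularly while C8 and C9 are still sp2 carbons. In one operation a tertiary C10 radical, freed from a cesium oxalate by photoredox catalysis, adds to C9, closes the δ-lactone (C7, O, C20, C10, C9, C8) and sets C10, C9 and C8. The precursor is the ring A carbinol oxalate with C1 and C6 masked as dioxolanes and C20 acylated by cyclohexa-1,4-diene-1-carboxylic acid.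

Key step: step 10

Numbering: atom labels C1–C20 are those of the ent-kaurane skeleton of the target. Ring A is C1–C5 and C10. The lactone is C7, O, C20, C10, C9, C8. Ring C is C8, C9, C11–C14. Ring D is C8, C15, C16, C13, C14.

Assumption: the phosphoramidite enantiomer named in step 1 is taken to deliver the alkenyl group to the face of 1 that gives 3S in 6; if the sense is opposite, its mirror image is used.

Design points:
- (a) Both carbonyl groups (C1, C6) are masked in one step and released in one step.
- (b) The carbinol centre C10 is drawn as the epimer that osmylation anti to C6 should give (10R). This centre is erased in step 10.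
- (c) The dienoic acid is made from propiolic acid, so the skipped diene never meets hydroxide.
- (d) The key step is redox-neutral and run at high dilution without an added hydrogen-atom donor, because the doubly allylic C11 and C14 methylenes of the acyl part are themselves hydrogen donors.

Step 1
Reactants: 1 4,4-dimethylcyclohex-2-en-1-one; 2 hex-1-yne; 3 Eschenmoser's salt (N,N-dimethylmethyleneiminium iodide)
Product: 6 (2R,3S)-2-[(dimethylamino)methyl]-3-[(E)-hex-1-en-1-yl]-4,4-dimethylcyclohexan-1-one, via (E)-hex-1-enyl(diisobutyl)alane 4 (not isolated), via diisobutylaluminium enolate 5 (not isolated)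
Conditions: 2, i-Bu2AlH, hexane, 50 °C; then 1, [Cu(MeCN)4]BF4 (5 mol %), (R)-BINOL phosphoramidite of bis[(S)-1-phenylethyl]amine (10 mol %), Et2O, −30 °C; then 3, THF, −30 °C → rt
Reagents that add atoms: none
Why: Copper-catalysed asymmetric conjugate addition of an alkenylalane sets C5 under ligand control, and the regiodefined aluminium enolate is caught in a Mannich reaction anti to the new substituent, so that C20 enters only at C10 (this second centre is removed in step 4).

Step 2
Reactants: 6 Mannich base
Product: 8 (1S,2R)-2-[(dimethylamino)methyl]-6,6-dimethyl-3-oxocyclohexane-1-carbaldehyde (kept as its tosylate salt), via secondary ozonide 7 (not isolated)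
Conditions: p-TsOH·H2O (1.05 equiv), O3, CH2Cl2, −78 °C; then Me2S, −78 °C → rt; crude salt carried on
Reagents that add atoms: ozone, [O-][O+]=O
Why: Ozonolysis with reductive work-up cleaves the only C=C bond and unveils C6 as the aldehyde, the amine being shielded from ozone as its ammonium salt and the hindered α-branched aldehyde being kept cold and non-basic so that C5 is not epimerised.

Step 3
Reactants: 8 keto aldehyde (tosylate salt)
Product: 9 1-[(6R,7S)-7-(1,3-dioxolan-2-yl)-8,8-dimethyl-1,4-dioxaspiro[4.5]decan-6-yl]-N,N-dimethylmethanamine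
Conditions: HOCH2CH2OH (10 equiv), p-TsOH·H2O (0.2 equiv extra), benzene, Dean–Stark, 80 °C; aq. NaOH work-up
Reagents that add atoms: ethylene glycol, OCCO
Why: Acid-catalysed double acetalisation with azeotropic removal of water masks C1 and C6 together at a stage where C10 is still a methine and C1 is therefore accessible, and no stereocentre is touched.

Step 4
Reactants: 9 amino bis-dioxolane
Product: 11 (7R)-7-(1,3-dioxolan-2-yl)-8,8-dimethyl-6-methylidene-1,4-dioxaspiro[4.5]decane, via amine N-oxide 10 (not isolated)
Conditions: mCPBA (1.05 equiv), CH2Cl2, 0 °C; basic alumina filtration; then toluene, 110 °C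
Reagents that add atoms: none
Why: N-Oxidation followed by thermal Cope elimination, a syn process whose only β-hydrogen is H10, gives the exocyclic C10=C20 alkene under neutral conditions that leave both acetals and C5 intact.

Step 5
Reactants: 11 exo-methylene bis-dioxolane
Product: 12 (6R,7R)-7-(1,3-dioxolan-2-yl)-6-(hydroxymethyl)-8,8-dimethyl-1,4-dioxaspiro[4.5]decan-6-ol
Conditions: OsO4 (3 mol %), NMO (1.5 equiv), acetone/H2O 5:1, rt
Reagents that add atoms: N-methylmorpholine N-oxide, C[N+]1([O-])CCOCC1; water, O
Why: Upjohn dihydroxylation of the only alkene, in which osmium should approach anti to the C5 substituent and the axial C4 methyl group to give the 10R carbinol, a centre that is erased in step 10.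

Step 6
Reactants: 13 buta-1,3-diene; 14 propiolic acid
Product: 15 cyclohexa-1,4-diene-1-carboxylic acid
Conditions: 13 (3 equiv), BHT (1 mol %), toluene, sealed tube, 90 °C
Reagents that add atoms: none
Why: The thermal Diels–Alder reaction of an alkynoic acid gives the skipped diene acid directly, so that no basic ester hydrolysis can conjugate or aromatise the diene.

Step 7
Reactants: 12 diol; 15 dienoic acid
Product: 16 [(6R,7R)-7-(1,3-dioxolan-2-yl)-6-hydroxy-8,8-dimethyl-1,4-dioxaspiro[4.5]decan-6-yl]methyl cyclohexa-1,4-diene-1-carboxylate
Conditions: EDC·HCl (1.3 equiv), DMAP (0.1 equiv), CH2Cl2, 0 °C → rt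
Reagents that add atoms: none
Why: Steglich-type carbodiimide esterification acylates the primary C20 hydroxyl selectively because the tertiary C10 hydroxyl is far more hindered.

Step 8
Reactants: 16 hydroxy ester; 17 methyl chlorooxoacetate
Product: 18 mixed methyl oxalate of the C10 tertiary alcohol (10R,5R)
Conditions: 17 (1.5 equiv), Et3N (2 equiv), DMAP (0.2 equiv), CH2Cl2, 0 °C → rt
Reagents that add atoms: none
Why: DMAP-catalysed acylation with the very electrophilic half-ester chloride of oxalic acid reaches even a hindered tertiary alcohol and leaves its configuration unchanged.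

Step 9
Reactants: 18 methyl oxalate
Product: 19 cesium oxalate of the ring A tertiary alcohol with C20 esterified by 15 (10R,5R)
Conditions: CsOH (1.0 equiv, 1 M aq.), THF, 0 °C, short contact; concentrate and dry
Reagents that add atoms: cesium hydroxide, [Cs+].[OH-]
Why: Chemoselective saponification works because the methyl ester of an oxalate is far more electrophilic than the dienoate or the tertiary alkyl oxalate ester, so one equivalent of hydroxide cleaves only it.

Step 10
Reactants: 19 cesium oxalate
Product: 20 cis-fused spiro-lactone cyclohexene (5R,8S,9R,10S; H8 and H9 cis; C9 anti to C6 on ring A)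
Conditions: Ir[dF(CF3)ppy]2(dtbbpy)PF6 (2 mol %), H2O (20 equiv), DME/DMF 3:1 (5 mM), blue LEDs, 60 °C, argon
Reagents that add atoms: none
Why: Proposed new method: the excited trivalent-iridium photocatalyst oxidises the oxalate carboxylate of 19, two molecules of CO2 depart, and the planar, nucleophilic tertiary radical at C10 adds to C9, the β-carbon of the tethered dienoate, after which the C8 α-ester radical is reduced by the divalent-iridium state and protonated by water, so the process is redox-neutral and needs no added hydrogen-atom donor. The closest known reaction types are intermolecular photoredox Giese couplings of tertiary alkyl cesium oxalates with acrylates, butenolides and cycloalkenones and endo-mode radical cyclisations of acrylate esters, but an ester-tethered closure of such a radical onto a β-substituted cycloalkenecarboxylate has not been shown. The δ-lactone (C7, O, C20, C10, C9, C8) closes in the 6-endo-trig mode because attack at C9 is polarity-matched and leaves an ester-stabilised radical, whereas 5-exo attack at C8 would be mismatched and leave an unstabilised secondary radical. C10 is controlled by ring A, where the axial methyl group on C4 and the dioxolanyl group on C5 screen one face, so C9 bonds anti to C6 from either carbinol epimer. C9 is controlled by the rotamer about the forming bond that places H9 under ring A, C11 beside the tied-back spiro-ketal at C1 and C8 beside C5 (the least secure element), and C8 by protonation of the enolate on the face bearing H9, which gives the cis fusion and is reset anyway in step 11. The step needs addition to outrun hydrogen abstraction from the doubly allylic C11 and C14 methylenes and to spare C12=C13, which high dilution, 60 °C to populate the reactive ester rotamer and the unactivated, remote nature of C12=C13 are meant to secure.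

Step 11
Reactants: 20 spiro-lactone; 21 2,3-dibromopropene
Product: 23 C8-(2-bromoallyl) spiro-lactone (5R,8R,9S,10S), via lithium enolate 22 (not isolated)
Conditions: LiN(i-Pr)2 (1.2 equiv), THF/DMPU 5:1, −78 °C; then 21 (2 equiv), −78 → −40 °C
Reagents that add atoms: none
Why: Lactone enolate alkylation (SN2 at the allylic bromide) in which the electrophile reaches C8 on the face that carries H9, because C10 and C11 tilt to the other face, so that C15 ends cis to H9 whichever C8 epimer of 20 is used.

Step 12
Reactants: 23 vinyl bromide
Product: 24 bicyclo[3.2.1]octane lactone with C16=C17 exo-methylene (5R,8R,9S,10S,13R)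
Conditions: Bu3SnH (1.5 equiv, syringe pump), AIBN (0.2 equiv), benzene (10 mM), 80 °C
Reagents that add atoms: none
Why: Tin hydride mediated 5-exo-trig cyclisation of the C16 vinyl radical onto C13 closes ring D, C13 being able to form only with the two-carbon bridge cis on ring C, and the resulting C12 radical is quenched by the stannane.

Step 13
Reactants: 24 exo-methylene compound
Product: 25 15-epi allylic alcohol (exo hydroxyl; 5R,8S,9S,10S,13R,15S)
Conditions: SeO2 (0.5 equiv), t-BuOOH (3 equiv, decane), CH2Cl2, 0 °C → rt
Reagents that add atoms: tert-butyl hydroperoxide, CC(C)(C)OO (oxygen passed on through SeO2, O=[Se]=O)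
Why: Selenium dioxide allylic oxidation (ene reaction then [2,3]-shift) attacks C15, the only usable allylic position since C13 is a bridgehead, and delivers oxygen on the open exo face.

Step 14
Reactants: 25 allylic alcohol
Product: 26 C15 ketone conjugated with C16=C17 (5R,8S,9S,10S,13R)
Conditions: Dess–Martin periodinane (1.5 equiv), CH2Cl2, 0 °C → rt
Reagents that add atoms: none
Why: Dess–Martin oxidation converts the allylic alcohol into the exo-methylene ketone and so removes the wrongly configured centre under mild non-aqueous conditions.

Step 15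
Reactants: 26 enone
Product: 27 allylic alcohol with endo hydroxyl (5R,8S,9S,10S,13R,15R)
Conditions: NaBH4 (1.2 equiv), CeCl3·7H2O (1.2 equiv), MeOH, −78 °C
Reagents that add atoms: none
Why: Luche 1,2-reduction in which hydride adds to C15 from the exo face (side of the C14 bridge) because the endo face is screened by the axial hydrogen on C11, while the C1 and C6 carbonyl groups are still masked.

Step 16
Reactants: 27 alcohol; 28 acetic anhydride
Product: 29 C15 acetate (5R,8S,9S,10S,13R,15R)
Conditions: 28 (3 equiv), DMAP (0.2 equiv), pyridine, rt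
Reagents that add atoms: none
Why: DMAP-catalysed acetylation of the only free hydroxyl proceeds at oxygen and therefore with retention at C15.

Step 17
Reactants: 29 acetate
Product: 30 C1 ketone C6 aldehyde (2,3-dihydro target; 5R,8S,9S,10S,13R,15R)
Conditions: 1 M aq. HCl/THF 1:3, 35 °C
Reagents that add atoms: water, O
Why: Aqueous acid hydrolysis releases both dioxolanes in one operation, while the lactone survives and the allylic acetate next to the electron-poor quaternary C8 resists ionisation.

Step 18
Reactants: 30 keto aldehyde
Product: 31 target, 15-acetoxy-1,6-dioxo-6,7-secokaura-2,16-dien-7,20-olide (5R,8S,9S,10S,13R,15R)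
Conditions: IBX (2.5 equiv), 4-methoxypyridine N-oxide (2.5 equiv), DMSO, rt → 40 °C
Reagents that add atoms: none
Why: IBX dehydrogenation of a ketone to the enone is regiochemically unambiguous here because C1 can enolise only towards C2 (C10 is quaternary), and the aldehyde cannot be dehydrogenated because C4 and C10 are both quaternary.

Compound list
1 | 4,4-dimethylcyclohex-2-en-1-one | CC1(C)CCC(=O)C=C1 | starting material
2 | hex-1-yne | C#CCCCC | starting material
3 | Eschenmoser's salt | C=[N+](C)C.[I-] | starting material
4 | (E)-hex-1-enyl(diisobutyl)alane | CCCC/C=C/[Al](CC(C)C)CC(C)C | intermediate (not isolated)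
5 | diisobutylaluminium enolate (C1=C10) of the 1,4-adduct | CCCC/C=C/[C@H]1C=C(O[Al](CC(C)C)CC(C)C)CCC1(C)C | intermediate (not isolated)
6 | (2R,3S)-2-[(dimethylamino)methyl]-3-[(E)-hex-1-en-1-yl]-4,4-dimethylcyclohexan-1-one | CCCC/C=C/[C@H]1[C@H](CN(C)C)C(=O)CCC1(C)C | intermediate
7 | secondary ozonide of 6 | CCCCC1OOC(O1)[C@H]2[C@H](CN(C)C)C(=O)CCC2(C)C | intermediate (not isolated)
8 | (1S,2R)-2-[(dimethylamino)methyl]-6,6-dimethyl-3-oxocyclohexane-1-carbaldehyde | O=C[C@H]1[C@H](CN(C)C)C(=O)CCC1(C)C | intermediate
9 | 1-[(6R,7S)-7-(1,3-dioxolan-2-yl)-8,8-dimethyl-1,4-dioxaspiro[4.5]decan-6-yl]-N,N-dimethylmethanamine | CN(C)C[C@@H]1C2(OCCO2)CCC(C)(C)[C@H]1C3OCCO3 | intermediate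
10 | N-oxide of 9 | C[N+](C)([O-])C[C@@H]1C2(OCCO2)CCC(C)(C)[C@H]1C3OCCO3 | intermediate (not isolated)
11 | (7R)-7-(1,3-dioxolan-2-yl)-8,8-dimethyl-6-methylidene-1,4-dioxaspiro[4.5]decane | C=C1C2(OCCO2)CCC(C)(C)[C@H]1C3OCCO3 | intermediate
12 | (6R,7R)-7-(1,3-dioxolan-2-yl)-6-(hydroxymethyl)-8,8-dimethyl-1,4-dioxaspiro[4.5]decan-6-ol | OC[C@@]1(O)C2(OCCO2)CCC(C)(C)[C@H]1C3OCCO3 | intermediate
13 | buta-1,3-diene | C=CC=C | starting material
14 | propiolic acid | C#CC(=O)O | starting material
15 | cyclohexa-1,4-diene-1-carboxylic acid | OC(=O)C1=CCC=CC1 | intermediate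
16 | C20 dienoate of diol 12 (tertiary C10 hydroxyl free) | O=C(OC[C@@]1(O)C2(OCCO2)CCC(C)(C)[C@H]1C3OCCO3)C4=CCC=CC4 | intermediate
17 | methyl chlorooxoacetate | COC(=O)C(Cl)=O | starting material
18 | mixed methyl oxalate of 16 | COC(=O)C(=O)O[C@]1(COC(=O)C2=CCC=CC2)C3(OCCO3)CCC(C)(C)[C@H]1C4OCCO4 | intermediate
19 | cesium oxalate, precursor of the key step | [Cs+].[O-]C(=O)C(=O)O[C@]1(COC(=O)C2=CCC=CC2)C3(OCCO3)CCC(C)(C)[C@H]1C4OCCO4 | intermediate
20 | cis-fused spiro-lactone cyclohexene (5R,8S,9R,10S), product of the key step | C1=CC[C@@H]2[C@H](C1)C(=O)OC[C@]23C4(OCCO4)CCC(C)(C)[C@H]3C5OCCO5 | intermediate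
21 | 2,3-dibromopropene | C=C(Br)CBr | starting material
22 | lithium enolate of 20 | [Li]OC1=C2CC=CC[C@H]2[C@]3(CO1)C4(OCCO4)CCC(C)(C)[C@H]3C5OCCO5 | intermediate (not isolated)
23 | C8-(2-bromoallyl) spiro-lactone (5R,8R,9S,10S) | C1=CC[C@@H]2[C@@](C1)(CC(Br)=C)C(=O)OC[C@]23C4(OCCO4)CCC(C)(C)[C@H]3C5OCCO5 | intermediate
24 | ring D closed exo-methylene lactone (5R,8R,9S,10S,13R) | C=C1[C@@H]2CC[C@@H]3[C@](C2)(C(=O)OC[C@]34C5(OCCO5)CCC(C)(C)[C@H]4C6OCCO6)C1 | intermediate
25 | 15S (exo) allylic alcohol | C=C1[C@@H]2CC[C@@H]3[C@](C2)(C(=O)OC[C@]34C5(OCCO5)CCC(C)(C)[C@H]4C6OCCO6)[C@H]1O | intermediate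
26 | C15 exo-methylene ketone | C=C1[C@@H]2CC[C@@H]3[C@](C2)(C(=O)OC[C@]34C5(OCCO5)CCC(C)(C)[C@H]4C6OCCO6)C1=O | intermediate
27 | 15R (endo) allylic alcohol | C=C1[C@@H]2CC[C@@H]3[C@](C2)(C(=O)OC[C@]34C5(OCCO5)CCC(C)(C)[C@H]4C6OCCO6)[C@@H]1O | intermediate
28 | acetic anhydride | CC(=O)OC(C)=O | starting material
29 | 15R acetate with C1 and C6 as dioxolanes | C=C1[C@@H]2CC[C@@H]3[C@](C2)(C(=O)OC[C@]34C5(OCCO5)CCC(C)(C)[C@H]4C6OCCO6)[C@@H]1OC(C)=O | intermediate
30 | 2,3-dihydro target (C1 ketone, C6 aldehyde) | C=C1[C@@H]2CC[C@@H]3[C@](C2)(C(=O)OC[C@]32C(=O)CCC(C)(C)[C@H]2C=O)[C@@H]1OC(C)=O | intermediate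
31 | target CNP0108627.4 (5R,8S,9S,10S,13R,15R) | C=C1[C@@H]2CC[C@@H]3[C@](C2)(C(=O)OC[C@]32C(=O)C=CC(C)(C)[C@H]2C=O)[C@@H]1OC(C)=O | target

Total step count: 18. Longest linear sequence: 17 (steps 1–5 and 7–18).

Steps most likely to fail

1. Step 10.
- What may go wrong: a doubly allylic hydrogen (C11 or C14) may transfer to the C10 radical, with aromatisation of the acyl part. Closure may be slow because the ester must leave its preferred rotamer. Facial selectivity at C9 may be poor.
- Fallback (sets out from 11, comes back at 20, known chemistry only): epoxidation of 11 with mCPBA/NaHCO3 gives the spiro-epoxide F1. Cp2TiCl (trivalent titanium, made from Cp2TiCl2 and Zn, with collidine hydrochloride) opens F1 reductively to the same C10 radical. This radical adds intermolecularly to unhindered 2,2,2-trifluoroethyl acrylate, and the titanium alkoxide on C20 then closes the ring to the spiro δ-lactone F2. LiN(i-Pr)2 followed by PhSeBr gives the α-phenylselenyl lactone F3, and H2O2 gives the α,β-unsaturated lactone F4. A thermal Diels–Alder reaction of F4 with butadiene 13 (sealed tube, BHT) then builds ring C with H8 and H9 cis and delivers 20.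

2. Step 1.
- What may go wrong: enantioselectivity may be low or transfer sluggish at the neopentyl β-carbon, isobutyl transfer may compete, and the enolate may be lost before the Mannich trap.
- Fallback (sets out from 1, comes back at 6): the addition is run with alane 4 and CuBr·SMe2 without a chiral ligand and trapped with 3 as before. This gives 6 together with its mirror image, the ent-Mannich base F5. Because 6 is a tertiary amine, the racemate is resolved classically by crystallising the salt with O,O′-dibenzoyltartaric acid (whichever enantiomer crystallises with 6), the dibenzoyltartrate salt F6. Aqueous base then releases 6.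

3. Step 18.
- What may go wrong: the free aldehyde may enolise under the oxidising conditions, with epimerisation at C5 or oxidation at that carbon, and conversion of the hindered ketone may be incomplete.
- Fallback (sets out from 29, comes back at 31): the two carbonyl groups are released one after the other. PPTS in wet acetone should first cleave the ketone-derived, strain-loaded dioxolane at C1 and give the keto acetal F7. IBX dehydrogenation with the aldehyde still masked gives the enone acetal F8. Aqueous trifluoroacetic acid in CH2Cl2 then frees C6 and gives 31.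

Further compounds
F1 | step 10 | spiro-epoxide of 11 (oxygen anti to C6) | C1O[C@@]12C3(OCCO3)CCC(C)(C)[C@H]2C4OCCO4
F2 | step 10 | spiro δ-lactone (C8 and C9 as CH2) | O=C1CC[C@]2(CO1)C3(OCCO3)CCC(C)(C)[C@H]2C4OCCO4
F3 | step 10 | α-phenylselenyl lactone (C8 epimers) | O=C1C([Se]c2ccccc2)C[C@]3(CO1)C4(OCCO4)CCC(C)(C)[C@H]3C5OCCO5
F4 | step 10 | α,β-unsaturated spiro δ-lactone (C8=C9) | O=C1C=C[C@]2(CO1)C3(OCCO3)CCC(C)(C)[C@H]2C4OCCO4
F5 | step 1 | ent-Mannich base (2S,3R), present with 6 in the racemate | CCCC/C=C/[C@@H]1[C@@H](CN(C)C)C(=O)CCC1(C)C
F6 | step 1 | salt of 6 with one enantiomer of O,O′-dibenzoyltartaric acid (the SMILES omits the configuration of the acid) | CCCC/C=C/[C@H]1[C@H](CN(C)C)C(=O)CCC1(C)C.OC(=O)C(OC(=O)c2ccccc2)C(OC(=O)c3ccccc3)C(O)=O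
F7 | step 18 | C1 ketone with C6 still a dioxolane | C=C1[C@@H]2CC[C@@H]3[C@](C2)(C(=O)OC[C@]34C(=O)CCC(C)(C)[C@H]4C5OCCO5)[C@@H]1OC(C)=O
F8 | step 18 | C1 enone with C6 still a dioxolane | C=C1[C@@H]2CC[C@@H]3[C@](C2)(C(=O)OC[C@]34C(=O)C=CC(C)(C)[C@H]4C5OCCO5)[C@@H]1OC(C)=O
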